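Read each flask at 20 h, but note that the earlier runs end at 15.0 h, so the asked row lies past the last reading.

| flask | substrate | partner | remark | time |
|---|---|---|---|---|
| delta | 0.015 M | 0.12 M | run made earlier |  |
| epsilon | 0.090 M | 0.12 M | run made earlier |  |
| Thursday's | 0.030 M | 0.120 M |  | 20 h |
| Sunday's | 0.040 M | 0.120 M |  | 20 h |
| Saturday's | 0.060 M | 0.120 M |  | 20 h |
| Tuesday's | 0.10 M | 0.120 M |  | 20 h |

- delta (time / h: target / %): 2.50: 11.7; 5.00: 20.1; 8.00: 26.8; 10.0: 29.1; 12.0: 32.1; 15.0: 34.5
- epsilon (time / h: target / %): 2.50: 10.9; 5.00: 17.9; 8.00: 21.7; 10.0: 23.8; 12.0: 23.3; 15.0: 24.1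

(each reading ± 0.5 percentage points)

1. [target] at the end for Thursday's, Sunday's, Saturday's, Tuesday's, in this order
2. how the row runs (falls, then rises / rises, then falls / rises all the way / hardly changes / falls all the way)

- the earlier runs were read with a standard deviation of 0.5 percentage points
- "hardly changes" means that all values lie within two and a half points (for a concentration: within two and a half percent of the largest)

Look at the delta run first: between 12.0 h and 15.0 h its yield still climbs, from 32.1% to 34.5%. Then look at the epsilon run, with 6.00 times the charge: its last readings are 23.8%, 23.3% and 24.1%. So at the last reading the yield is lower in the epsilon run than in the delta run, but the question asks for a concentration, so multiply each last yield by its charge, which gives 0.00517 M and 0.0217 M.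

Divide the logarithm of the ratio of these concentrations by the logarithm of the ratio of the charges. This gives 0.800, the return exponent, an apparent order of late target concentration in substrate charge at fixed partner. It stands above zero, so my reckoning has the row rising.

Carry it from the epsilon run to Tuesday's: 0.0236 M. Carry it from the delta run to Thursday's: 0.00901 M. Expect that last figure to run low, since it rests on the reading at 15.0 h and the delta run was still climbing at that reading.

The forecast gives 0.0098 M, 0.0124 M, 0.0167 M and 0.0232 M, and its shape is rises all the way: “Target concentration keeps rising with charge, but with diminishing returns.” For Thursday's it stands at 0.0098 M against my 0.00901 M.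

The flasks give 0.00980 M, 0.0124 M, 0.0170 M and 0.0239 M, and the row rises all the way.

    substrate + partner → target (k = 1.37 × 10⁻⁴ L mol⁻¹ s⁻¹)
    substrate + 2 partner → side product (k = 2.94 × 10⁻⁴ L² mol⁻² s⁻¹)
    2 substrate → homo dimer (k = 8.69 × 10⁻⁵ L mol⁻¹ s⁻¹)
    partner → decomposed reagent (k = 1.49 × 10⁻⁵ s⁻¹)
    target → over-reaction product (k = 4.88 × 10⁻⁶ s⁻¹)

From Thursday's to Tuesday's the return exponent reads 0.740, and from Saturday's to Tuesday's 0.667, both above zero. In Thursday's flask, target is made 5.34 times faster than it is used up at 6.95 h, each step taken net. At 20.0 h Thursday's flask still holds 38% of its substrate and 27% of its partner, with 8.62% of the substrate charged standing as over-reaction product, and the ratio of target made to target used up, each step taken net, has fallen to 1.07.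

Readings and results were computed for substances that don't exist, noise included.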